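**Retrosynthetic overview**
1. Feature: the tertiary isopropyl carbinol C4 of the cyclopentane is bonded to the ring-fusion methine C5, which lies beside the oxygen-bearing C6 of the seven-membered ring. C4–C5 is therefore cut as the insertion of a C5 carbenoid, held next to a C6 ketone, into the C4–H bond of a secondary isopropyl carbinol silyl ether. Numbering: C1 methyl-bearing fusion carbon, C2/C3 ring CH2, C4 carbinol, C5 fusion CH, C6 veratrate carbon, C7 CH2, C8=C9 methyl alkene, C10 angelate carbon.
2. Target 34 ⇒ 6,10-diol esters ⇒ 8-en-6-one 26 (C6 set by reduction directed by the C4 hydroxyl) ⇒ 8-methyl-7-en-6-one 24 by deconjugation ⇒ trans-hydroazulen-6-one 20 (two Saegusa oxidations around a methyl cuprate addition).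
3. 20 ⇒ cis-fused 19 by C5 epimerisation ⇒ diazo ketone 18: Rh2(OAc)4 C–H insertion closes the five-membered ring onto the seven-membered ring with retention at C4.
4. 18 ⇒ enone 14 (methyl cuprate anti to the C10 silyl ether, regiospecific enolate, diazo transfer) ⇒ (R)-4-silyloxycycloheptenone 6 (desymmetrised meso diacetate of cyclohepta-1,3-diene) + Grignard reagent from hydroxy ester 8 (Noyori hydrogenation).
5. Ring order: the seven-membered ring is bought; the five-membered ring is formed in the key step.

Key step: step 13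

Convention: β is the face of the C1 methyl group, α the opposite face.

Assumption: the lipase in step 2 hydrolyses the acetate on the (R)-configured carbon of 2, the usual preference of lipases for secondary carbinols. An enzyme of the opposite preference would give the same monoacetate 3 by acylation of the meso diol.

Remark: the C10 carbinol centre is never taken through a ketone. Hydride return to a C10 ketone would be expected anti to the adjacent C1 methyl and would give the 10β epimer, so the C8 methyl and the C8=C9 alkene are brought in from the C6 ketone.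

Remark: 23 is a mixture of C8 epimers; this centre is erased within the same step.

**Step 1**
Reactants: 1 cyclohepta-1,3-diene
Product: 2 cis-cyclohept-2-ene-1,4-diyl diacetate (meso)
Conditions: Pd(OAc)2 (5 mol %), LiOAc, LiCl (cat.), p-benzoquinone, AcOH, rt
Reagents that add atoms: acetic acid, CC(=O)O
Why: Palladium-catalysed 1,4-diacetoxylation of a cyclic 1,3-diene, in which catalytic chloride should steer the second acetate to the same face and give the cis (meso) diacetate.

**Step 2**
Reactants: 2 cis-cyclohept-2-ene-1,4-diyl diacetate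
Product: 3 (1S,4R)-4-hydroxycyclohept-2-en-1-yl acetate
Conditions: lipase PS (Burkholderia cepacia), phosphate buffer pH 7, rt
Reagents that add atoms: none
Why: Enzymatic desymmetrisation of a meso diacetate, in which the lipase should hydrolyse the acetate on the (R)-configured carbon, so that the free hydroxyl marks the future C10 and the remaining acetate the future C6.

**Step 3**
Reactants: 3 (1S,4R)-4-hydroxycyclohept-2-en-1-yl acetate
Product: 4 (1S,4R)-4-(tert-butyldimethylsilyloxy)cyclohept-2-en-1-yl acetate
Conditions: TBSCl, imidazole, DMF, rt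
Reagents that add atoms: tert-butyldimethylsilyl chloride, CC(C)(C)[Si](C)(C)Cl
Why: Imidazole-promoted silylation of the secondary alcohol, which fixes the oxygen of the future C10 stereocentre as a bulky ether.

**Step 4**
Reactants: 4 (1S,4R)-4-(tert-butyldimethylsilyloxy)cyclohept-2-en-1-yl acetate
Product: 5 (1S,4R)-4-(tert-butyldimethylsilyloxy)cyclohept-2-en-1-ol
Conditions: K2CO3, MeOH, 0 °C → rt
Reagents that add atoms: none
Why: Methanolysis (transesterification) of the acetate, to which the silyl ether is stable.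

**Step 5**
Reactants: 5 (1S,4R)-4-(tert-butyldimethylsilyloxy)cyclohept-2-en-1-ol
Product: 6 (R)-4-(tert-butyldimethylsilyloxy)cyclohept-2-en-1-one
Conditions: Dess–Martin periodinane, NaHCO3, CH2Cl2, rt
Reagents that add atoms: none
Why: Dess–Martin oxidation of the allylic alcohol to the enone, which leaves the silyloxy-bearing (R) carbon as the only stereocentre.

**Step 6**
Reactants: 7 ethyl 4-methyl-3-oxopentanoate
Product: 8 ethyl (R)-3-hydroxy-4-methylpentanoate
Conditions: RuCl2[(S)-BINAP] (0.1 mol %), H2 (50 atm), EtOH, 50 °C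
Reagents that add atoms: none
Why: Noyori asymmetric hydrogenation of a β-keto ester, in which the (S)-BINAP ligand should set the (R)-carbinol (R because isopropyl outranks CH2CO2Et).

**Step 7**
Reactants: 8 ethyl (R)-3-hydroxy-4-methylpentanoate
Product: 9 ethyl (R)-4-methyl-3-(triethylsilyloxy)pentanoate
Conditions: TESCl, imidazole, DMF, 0 °C → rt
Reagents that add atoms: chlorotriethylsilane, CC[Si](CC)(CC)Cl
Why: Silylation of the secondary alcohol gives the ether that later activates the C4–H bond and is cleaved more easily than the tert-butyldimethylsilyl ether.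

**Step 8**
Reactants: 9 ethyl (R)-4-methyl-3-(triethylsilyloxy)pentanoate
Product: 10 (R)-4-methyl-3-(triethylsilyloxy)pentan-1-ol
Conditions: iBu2AlH (2.2 equiv), CH2Cl2, −78 → 0 °C; Rochelle salt
Reagents that add atoms: none
Why: Hydride reduction of the ester to the primary alcohol, which does not touch the silyl ether or the stereocentre.

**Step 9**
Reactants: 10 (R)-4-methyl-3-(triethylsilyloxy)pentan-1-ol
Product: 11 (R)-1-bromo-4-methyl-3-(triethylsilyloxy)pentane
Conditions: CBr4, PPh3, 2,6-lutidine, CH2Cl2, 0 °C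
Reagents that add atoms: tetrabromomethane, BrC(Br)(Br)Br
Why: Appel reaction at the primary alcohol under buffered conditions that the secondary triethylsilyl ether should survive.

**Step 10**
Reactants: 11 (R)-1-bromo-4-methyl-3-(triethylsilyloxy)pentane; 6 (R)-4-(tert-butyldimethylsilyloxy)cyclohept-2-en-1-one
Product: 14 (R)-4-(tert-butyldimethylsilyloxy)-3-[(R)-4-methyl-3-(triethylsilyloxy)pentyl]cyclohept-2-en-1-one, via Grignard reagent 12 (not isolated), via trimethylsilyl enol ether 13 (not isolated)
Conditions: Mg, THF, rt; then 6, CuBr·SMe2 (10 mol %), TMSCl, THF, −78 °C; then Pd(OAc)2 (1.05 equiv), MeCN, rt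
Reagents that add atoms: none
Why: Copper-catalysed conjugate addition of the Grignard reagent with silyl trapping, followed by Saegusa–Ito oxidation of the enol ether, gives the β-alkyl enone; the stereocentre made in the addition is erased again.

**Step 11**
Reactants: 14 (R)-4-(tert-butyldimethylsilyloxy)-3-[(R)-4-methyl-3-(triethylsilyloxy)pentyl]cyclohept-2-en-1-one
Product: 15 trimethylsilyl enol ether of (3S,4R)-4-(tert-butyldimethylsilyloxy)-3-methyl-3-[(R)-4-methyl-3-(triethylsilyloxy)pentyl]cycloheptanone (enol double bond between C1 and C2 of the cycloheptanone, methyl trans to the ring silyloxy group)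
Conditions: MeLi, CuI, Et2O, 0 °C; then 14, TMSCl, THF, −78 → −40 °C
Reagents that add atoms: lithium dimethylcuprate (from methyllithium, C[Li], and CuI), [Li+].C[Cu-]C; chlorotrimethylsilane, C[Si](C)(C)Cl
Why: Gilman conjugate addition accelerated by TMSCl, in which the methyl should enter anti to the adjacent silyloxy group and set the quaternary C1 with methyl trans to the C10 oxygen, while the enolate is trapped regiospecifically at C5.

**Step 12**
Reactants: 15 trimethylsilyl enol ether from step 11
Product: 18 (3S,4R)-4-(tert-butyldimethylsilyloxy)-2-diazo-3-methyl-3-[(R)-4-methyl-3-(triethylsilyloxy)pentyl]cycloheptan-1-one, via lithium enolate 16 (not isolated), via trifluoroacetyl ketone 17 (not isolated)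
Conditions: MeLi, THF, 0 °C; CF3CO2CH2CF3, −78 °C; then MsN3, Et3N, H2O, MeCN, rt
Reagents that add atoms: methanesulfonyl azide, CS(=O)(=O)N=[N+]=[N-]
Why: The silyl enol ether gives the regiospecific lithium enolate, which is C-trifluoroacetylated and then undergoes detrifluoroacetylative diazo transfer, so the diazo group lands on C5 (next to the quaternary carbon) and not on C7.

**Step 13**
Reactants: 18 (3S,4R)-4-(tert-butyldimethylsilyloxy)-2-diazo-3-methyl-3-[(R)-4-methyl-3-(triethylsilyloxy)pentyl]cycloheptan-1-one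
Product: 19 cis-fused 10α-(tert-butyldimethylsilyloxy)-4α-isopropyl-1β-methyl-4β-(triethylsilyloxy)perhydroazulen-6-one (5β-H)
Conditions: Rh2(OAc)4 (1 mol %), CH2Cl2, rt, slow addition of 18
Reagents that add atoms: none
Why: Rh2(OAc)4 expels N2 from 18 to give a carbenoid of divalent rhodium at C5, which inserts into the oxygen-activated methine C4–H bond through a three-centre transition state held in a five-membered ring; this is the known rhodium-carbenoid 1,5 C–H insertion of α-diazo ketones into tertiary and ether-activated C–H bonds. The cyclopentane C1–C2–C3–C4–C5 closes by this 1,5-insertion (bond C4–C5), since C4–H is the only C–H bond that a five-membered transition state can reach apart from strained transannular positions. C4 becomes the tertiary carbinol with retention, so its configuration is that of the (R)-carbinol from step 6, and C5 is attacked from the face on which the tether hangs from C1, which gives the cis ring fusion that step 14 corrects. The carbenoid has no β-hydrogen (C1 is quaternary, C6 is the carbonyl), so a 1,2-hydride shift cannot compete, and the bulky silyl ethers disfavour oxonium ylide formation. The step needs site selectivity for C4–H and a concerted insertion; both rest on the ring size of the transition state and on the activation of C4–H by the silyloxy group.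

**Step 14**
Reactants: 19 cis-fused hydroazulen-6-one
Product: 20 trans-fused 10α-(tert-butyldimethylsilyloxy)-4α-isopropyl-1β-methyl-4β-(triethylsilyloxy)perhydroazulen-6-one (5α-H)
Conditions: DBU, toluene, 50 °C
Reagents that add atoms: none
Why: Base-mediated epimerisation α to the ketone, in which the trans-fused isomer should be favoured because it turns C6 away from the cis-vicinal isopropyl group on the cyclopentane.

**Step 15**
Reactants: 20 trans-fused hydroazulen-6-one
Product: 22 trans-fused 10α-(tert-butyldimethylsilyloxy)-4α-isopropyl-1β-methyl-4β-(triethylsilyloxy)hydroazulen-7-en-6-one, via trimethylsilyl enol ether 21 (not isolated)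
Conditions: LiN(iPr)2, TMSCl, THF, −78 °C; then Pd(OAc)2 (1.05 equiv), MeCN, rt
Reagents that add atoms: none
Why: Kinetic deprotonation at the open C7 methylene (C5 is a shielded methine), silyl trapping and Saegusa–Ito oxidation give the 7-en-6-one without touching C5.

**Step 16**
Reactants: 22 trans-fused 7-en-6-one
Product: 24 trans-fused 10α-(tert-butyldimethylsilyloxy)-4α-isopropyl-1β,8-dimethyl-4β-(triethylsilyloxy)hydroazulen-7-en-6-one, via trimethylsilyl enol ether 23 (not isolated)
Conditions: Me2CuLi, TMSCl, THF, −78 °C; then Pd(OAc)2 (1.05 equiv), MeCN, rt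
Reagents that add atoms: lithium dimethylcuprate (from methyllithium, C[Li], and CuI), [Li+].C[Cu-]C
Why: Gilman conjugate addition puts the methyl on C8 and Saegusa–Ito oxidation of the trapped enol ether restores the enone, now with the C8 methyl on the alkene.

**Step 17**
Reactants: 24 trans-fused 8-methyl-7-en-6-one
Product: 26 trans-fused 10α-(tert-butyldimethylsilyloxy)-4α-isopropyl-1β,8-dimethyl-4β-(triethylsilyloxy)hydroazulen-8-en-6-one, via potassium dienolate 25 (not isolated)
Conditions: KN(SiMe3)2, THF, −78 °C; then AcOH, −78 °C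
Reagents that add atoms: none
Why: Deconjugation by kinetic α-protonation of the linear dienolate: γ-deprotonation at the ring methylene C9, which is syn to the carbonyl across the alkene, then protonation at C7, moves the alkene to C8=C9 and leaves C10 untouched.

**Step 18**
Reactants: 26 trans-fused 8-en-6-one
Product: 27 trans-fused 10α-(tert-butyldimethylsilyloxy)-4β-hydroxy-4α-isopropyl-1β,8-dimethylhydroazulen-8-en-6-one
Conditions: HF·pyridine, pyridine, THF, 0 °C
Reagents that add atoms: none
Why: Buffered fluoride desilylation, in which the triethylsilyl ether should cleave well before the tert-butyldimethylsilyl ether, frees the C4 carbinol that directs the next step.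

**Step 19**
Reactants: 27 4β-hydroxy-8-en-6-one
Product: 28 trans-fused 10α-(tert-butyldimethylsilyloxy)-4α-isopropyl-1β,8-dimethylhydroazulen-8-ene-4β,6α-diol
Conditions: Me4NBH(OAc)3, MeCN/AcOH, −30 °C
Reagents that add atoms: none
Why: Evans–Saksena hydroxyl-directed reduction, in which the borohydride bound to the C4 oxygen delivers hydride to the β-face of C6 (the face external hydride would avoid because of the C1 methyl), so the new C6 hydroxyl is α, cis to H5.

**Step 20**
Reactants: 28 4β,6α-diol; 29 3,4-dimethoxybenzoyl chloride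
Product: 30 trans-fused 10α-(tert-butyldimethylsilyloxy)-4β-hydroxy-4α-isopropyl-1β,8-dimethylhydroazulen-8-en-6α-yl 3,4-dimethoxybenzoate
Conditions: DMAP, Et3N, CH2Cl2, 0 °C → rt
Reagents that add atoms: none
Why: DMAP-catalysed acylation of the secondary C6 alcohol, with the tertiary C4 alcohol next to isopropyl too hindered to react.

**Step 21**
Reactants: 30 6α-veratrate silyl ether
Product: 31 trans-fused 4β,10α-dihydroxy-4α-isopropyl-1β,8-dimethylhydroazulen-8-en-6α-yl 3,4-dimethoxybenzoate
Conditions: TBAF, AcOH, THF, rt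
Reagents that add atoms: none
Why: Buffered fluoride desilylation of the allylic C10 ether, which leaves both the ester and the C10 configuration carried since compound 3 intact.

**Step 22**
Reactants: 31 6α-veratrate 4β,10α-diol; 32 angelic acid
Product: 34 target (10α-angelate, 6α-veratrate, 4β-hydroxy), via mixed anhydride 33 (not isolated)
Conditions: 32, 2,4,6-trichlorobenzoyl chloride, Et3N, toluene, rt; then 31, 80 °C
Reagents that add atoms: none
Why: Yamaguchi-type esterification through the mixed anhydride, run without DMAP so that the Z-alkene should not isomerise to the tiglate, acylates the secondary allylic C10 alcohol with retention while the tertiary C4 alcohol stays free.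

**Compound list**
1 | cyclohepta-1,3-diene | C1=CC=CCCC1 | starting material
2 | cis-cyclohept-2-ene-1,4-diyl diacetate (meso) | CC(=O)O[C@H]1CCC[C@@H](OC(C)=O)C=C1 | intermediate
3 | (1S,4R)-4-hydroxycyclohept-2-en-1-yl acetate | CC(=O)O[C@H]1CCC[C@@H](O)C=C1 | intermediate
4 | (1S,4R)-4-(tert-butyldimethylsilyloxy)cyclohept-2-en-1-yl acetate | CC(=O)O[C@H]1CCC[C@@H](O[Si](C)(C)C(C)(C)C)C=C1 | intermediate
5 | (1S,4R)-4-(tert-butyldimethylsilyloxy)cyclohept-2-en-1-ol | O[C@H]1CCC[C@@H](O[Si](C)(C)C(C)(C)C)C=C1 | intermediate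
6 | (R)-4-(tert-butyldimethylsilyloxy)cyclohept-2-en-1-one | O=C1CCC[C@@H](O[Si](C)(C)C(C)(C)C)C=C1 | intermediate
7 | ethyl 4-methyl-3-oxopentanoate | CCOC(=O)CC(=O)C(C)C | starting material
8 | ethyl (R)-3-hydroxy-4-methylpentanoate | CCOC(=O)C[C@@H](O)C(C)C | intermediate
9 | ethyl (R)-4-methyl-3-(triethylsilyloxy)pentanoate | CCOC(=O)C[C@@H](O[Si](CC)(CC)CC)C(C)C | intermediate
10 | (R)-4-methyl-3-(triethylsilyloxy)pentan-1-ol | OCC[C@@H](O[Si](CC)(CC)CC)C(C)C | intermediate
11 | (R)-1-bromo-4-methyl-3-(triethylsilyloxy)pentane | BrCC[C@@H](O[Si](CC)(CC)CC)C(C)C | intermediate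
12 | [(R)-4-methyl-3-(triethylsilyloxy)pentyl]magnesium bromide | Br[Mg]CC[C@@H](O[Si](CC)(CC)CC)C(C)C | intermediate
13 | trimethylsilyl enol ether of the conjugate adduct (chain trans to the ring silyloxy group) | C[Si](C)(C)OC1=C[C@@H](CC[C@@H](O[Si](CC)(CC)CC)C(C)C)[C@H](O[Si](C)(C)C(C)(C)C)CCC1 | intermediate
14 | (R)-4-(tert-butyldimethylsilyloxy)-3-[(R)-4-methyl-3-(triethylsilyloxy)pentyl]cyclohept-2-en-1-one | O=C1C=C(CC[C@@H](O[Si](CC)(CC)CC)C(C)C)[C@H](O[Si](C)(C)C(C)(C)C)CCC1 | intermediate
15 | trimethylsilyl enol ether of (3S,4R)-4-(tert-butyldimethylsilyloxy)-3-methyl-3-[(R)-4-methyl-3-(triethylsilyloxy)pentyl]cycloheptanone | C[Si](C)(C)OC1=C[C@](C)(CC[C@@H](O[Si](CC)(CC)CC)C(C)C)[C@H](O[Si](C)(C)C(C)(C)C)CCC1 | intermediate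
16 | lithium enolate corresponding to 15 | [Li]OC1=C[C@](C)(CC[C@@H](O[Si](CC)(CC)CC)C(C)C)[C@H](O[Si](C)(C)C(C)(C)C)CCC1 | intermediate
17 | 2-trifluoroacetyl ketone (C2 of the cycloheptanone not defined, enolised) | O=C1CCC[C@@H](O[Si](C)(C)C(C)(C)C)[C@@](C)(CC[C@@H](O[Si](CC)(CC)CC)C(C)C)C1C(=O)C(F)(F)F | intermediate
18 | (3S,4R)-4-(tert-butyldimethylsilyloxy)-2-diazo-3-methyl-3-[(R)-4-methyl-3-(triethylsilyloxy)pentyl]cycloheptan-1-one | [N-]=[N+]=C1C(=O)CCC[C@@H](O[Si](C)(C)C(C)(C)C)[C@@]1(C)CC[C@@H](O[Si](CC)(CC)CC)C(C)C | intermediate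
19 | cis-fused (5β-H) 10α-(tert-butyldimethylsilyloxy)-4α-isopropyl-1β-methyl-4β-(triethylsilyloxy)perhydroazulen-6-one | O=C1CCC[C@@H](O[Si](C)(C)C(C)(C)C)[C@@]2(C)CC[C@@](O[Si](CC)(CC)CC)(C(C)C)[C@@H]12 | intermediate
20 | trans-fused (5α-H) epimer of 19 | O=C1CCC[C@@H](O[Si](C)(C)C(C)(C)C)[C@@]2(C)CC[C@@](O[Si](CC)(CC)CC)(C(C)C)[C@H]12 | intermediate
21 | trimethylsilyl enol ether of 20 (C6=C7) | C[Si](C)(C)OC1=CCC[C@@H](O[Si](C)(C)C(C)(C)C)[C@@]2(C)CC[C@@](O[Si](CC)(CC)CC)(C(C)C)[C@H]12 | intermediate
22 | trans-fused 7-en-6-one | O=C1C=CC[C@@H](O[Si](C)(C)C(C)(C)C)[C@@]2(C)CC[C@@](O[Si](CC)(CC)CC)(C(C)C)[C@H]12 | intermediate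
23 | 8-methyl trimethylsilyl enol ether (C6=C7, C8 epimers) | C[Si](C)(C)OC1=CC(C)C[C@@H](O[Si](C)(C)C(C)(C)C)[C@@]2(C)CC[C@@](O[Si](CC)(CC)CC)(C(C)C)[C@H]12 | intermediate
24 | trans-fused 8-methyl-7-en-6-one | O=C1C=C(C)C[C@@H](O[Si](C)(C)C(C)(C)C)[C@@]2(C)CC[C@@](O[Si](CC)(CC)CC)(C(C)C)[C@H]12 | intermediate
25 | potassium 6,8-dienolate of 24 | [K]OC1=CC(C)=C[C@@H](O[Si](C)(C)C(C)(C)C)[C@@]2(C)CC[C@@](O[Si](CC)(CC)CC)(C(C)C)[C@H]12 | intermediate
26 | trans-fused 8-methyl-8-en-6-one | O=C1CC(C)=C[C@@H](O[Si](C)(C)C(C)(C)C)[C@@]2(C)CC[C@@](O[Si](CC)(CC)CC)(C(C)C)[C@H]12 | intermediate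
27 | 4β-hydroxy-8-methyl-8-en-6-one, 10α-silyl ether | O=C1CC(C)=C[C@@H](O[Si](C)(C)C(C)(C)C)[C@@]2(C)CC[C@@](O)(C(C)C)[C@H]12 | intermediate
28 | 4β,6α-diol, 10α-silyl ether | O[C@H]1CC(C)=C[C@@H](O[Si](C)(C)C(C)(C)C)[C@@]2(C)CC[C@@](O)(C(C)C)[C@H]12 | intermediate
29 | 3,4-dimethoxybenzoyl chloride | COc1ccc(cc1OC)C(Cl)=O | starting material
30 | 6α-veratrate, 4β-ol, 10α-silyl ether | COc1ccc(cc1OC)C(=O)O[C@H]1CC(C)=C[C@@H](O[Si](C)(C)C(C)(C)C)[C@@]2(C)CC[C@@](O)(C(C)C)[C@H]12 | intermediate
31 | 6α-veratrate, 4β,10α-diol | COc1ccc(cc1OC)C(=O)O[C@H]1CC(C)=C[C@@H](O)[C@@]2(C)CC[C@@](O)(C(C)C)[C@H]12 | intermediate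
32 | angelic acid | C/C=C(/C)C(=O)O | starting material
33 | angelic 2,4,6-trichlorobenzoic anhydride | C/C=C(/C)C(=O)OC(=O)c1c(Cl)cc(Cl)cc1Cl | intermediate
34 | CNP0142353.1 | C/C=C(/C)C(=O)O[C@@H]1C=C(C)C[C@H](OC(=O)c2ccc(OC)c(OC)c2)[C@@H]2[C@]1(C)CC[C@@]2(O)C(C)C | target

**Step count**
Total: 22 steps. Longest linear sequence: 18 steps (steps 1–5 and 10–22, from cyclohepta-1,3-diene); the side-chain branch (steps 6–9) joins in step 10.

**Steps most likely to fail**

Step 13 (C–H insertion). The electrophilic carbenoid may abstract hydride from the oxygen-bearing C4–H in a stepwise way, with loss of configuration at C4 or fragmentation, or it may be consumed by Wolff ring contraction. Fallback, from 14 back to 20: the C4–C5 bond is made by an aldol reaction under thermodynamic control. PPTS in MeOH should remove the secondary triethylsilyl group of 14 to give the hydroxy enone F1. Dess–Martin oxidation gives the isopropyl ketone F2. Me2CuLi/TMSCl and acidic work-up give the 3-methyl diketone F3, with methyl anti to the silyloxy group. KOH in MeOH at 0 °C closes the cyclopentane by an equilibrating intramolecular aldol reaction to the trans-fused ketol F4. This isomer should be favoured because the hydroxyl, not the isopropyl group, sits cis-1,3 to the C1 methyl and can hydrogen-bond to the C6 carbonyl. TESOTf/2,6-lutidine then gives 20. This path gives up the stereospecific transfer from the carbinol, so the C4 configuration would rest on the equilibrium.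

Step 17 (deconjugation). Deprotonation may occur at the C8 methyl instead of C9, the dienolate may expel the axial C10 silyloxy group by 1,6-elimination, or the alkene may move back into conjugation on quench. Fallback, from 20 to 34: the C8=C9 alkene is built from a C10 ketone and C10 is restored by inversion. HF·pyridine frees the C4 carbinol of 20 to give the trans ketol F4 (the compound of the fallback to step 13). Me4NBH(OAc)3 reduces it under the same hydroxyl direction as in step 19 to the saturated 4β,6α-diol F6. Chloride 29 with DMAP gives the 6α-veratrate F7. TBAF/AcOH frees the C10 alcohol F8. Dess–Martin oxidation gives the 10-ketone F9. IBX in DMSO at 70 °C dehydrogenates it to the 8-en-10-one F10, C9 being the only enolisable position. Excess Me2CuLi at −78 °C gives the 8-methyl ketone F11. A second IBX dehydrogenation gives the 8-methyl-8-en-10-one F12. Luche reduction (NaBH4, CeCl3·7H2O, MeOH, −78 °C) should deliver hydride anti to the C1 methyl and give the 10β-allylic alcohol F13. Mitsunobu esterification with angelic acid 32 (PPh3, DIAD, toluene) inverts C10 and gives 34.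

Step 14 (C5 epimerisation). The equilibrium may not lie on the trans side, or the C5 enolate may expel the C4 silyloxy group by β-elimination. Fallback, from 19 back to 20: the equilibration is run on the free carbinol, where only the trans isomer can hydrogen-bond to the ketone. HF·pyridine removes the triethylsilyl group of 19 to give the cis-fused ketol F5. DBU in toluene at rt equilibrates it (directly and through reversible retro-aldol opening) to the trans ketol F4. TESOTf/2,6-lutidine gives 20.

**Further compounds**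
F1 | step 13 | (R)-4-(tert-butyldimethylsilyloxy)-3-[(R)-3-hydroxy-4-methylpentyl]cyclohept-2-en-1-one | O=C1C=C(CC[C@@H](O)C(C)C)[C@H](O[Si](C)(C)C(C)(C)C)CCC1
F2 | step 13 | (R)-4-(tert-butyldimethylsilyloxy)-3-(4-methyl-3-oxopentyl)cyclohept-2-en-1-one | O=C1C=C(CCC(=O)C(C)C)[C@H](O[Si](C)(C)C(C)(C)C)CCC1
F3 | step 13 | (3S,4R)-4-(tert-butyldimethylsilyloxy)-3-methyl-3-(4-methyl-3-oxopentyl)cycloheptan-1-one | O=C1C[C@](C)(CCC(=O)C(C)C)[C@H](O[Si](C)(C)C(C)(C)C)CCC1
F4 | step 13 | trans-fused 10α-(tert-butyldimethylsilyloxy)-4β-hydroxy-4α-isopropyl-1β-methylperhydroazulen-6-one | O=C1CCC[C@@H](O[Si](C)(C)C(C)(C)C)[C@@]2(C)CC[C@@](O)(C(C)C)[C@H]12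
F5 | step 14 | cis-fused (5β-H) 10α-(tert-butyldimethylsilyloxy)-4β-hydroxy-4α-isopropyl-1β-methylperhydroazulen-6-one | O=C1CCC[C@@H](O[Si](C)(C)C(C)(C)C)[C@@]2(C)CC[C@@](O)(C(C)C)[C@@H]12
F6 | step 17 | saturated 4β,6α-diol, 10α-silyl ether | O[C@H]1CCC[C@@H](O[Si](C)(C)C(C)(C)C)[C@@]2(C)CC[C@@](O)(C(C)C)[C@H]12
F7 | step 17 | saturated 6α-veratrate, 10α-silyl ether | COc1ccc(cc1OC)C(=O)O[C@H]1CCC[C@@H](O[Si](C)(C)C(C)(C)C)[C@@]2(C)CC[C@@](O)(C(C)C)[C@H]12
F8 | step 17 | saturated 6α-veratrate, 4β,10α-diol | COc1ccc(cc1OC)C(=O)O[C@H]1CCC[C@@H](O)[C@@]2(C)CC[C@@](O)(C(C)C)[C@H]12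
F9 | step 17 | 6α-veratrate 10-ketone | COc1ccc(cc1OC)C(=O)O[C@H]1CCCC(=O)[C@@]2(C)CC[C@@](O)(C(C)C)[C@H]12
F10 | step 17 | 6α-veratrate 8-en-10-one | COc1ccc(cc1OC)C(=O)O[C@H]1CC=CC(=O)[C@@]2(C)CC[C@@](O)(C(C)C)[C@H]12
F11 | step 17 | 6α-veratrate 8-methyl-10-ketone (C8 epimers) | COc1ccc(cc1OC)C(=O)O[C@H]1CC(C)CC(=O)[C@@]2(C)CC[C@@](O)(C(C)C)[C@H]12
F12 | step 17 | 6α-veratrate 8-methyl-8-en-10-one | COc1ccc(cc1OC)C(=O)O[C@H]1CC(C)=CC(=O)[C@@]2(C)CC[C@@](O)(C(C)C)[C@H]12
F13 | step 17 | 6α-veratrate 4β,10β-diol (C10 epimer of 31) | COc1ccc(cc1OC)C(=O)O[C@H]1CC(C)=C[C@H](O)[C@@]2(C)CC[C@@](O)(C(C)C)[C@H]12
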